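Everything rests on cutting ring A (C1 OH, C2 OAr, C3 Br, C4 OMe, C5 Br, C6 H) at C2-C3 and C5-C6. The feature exploited is its oxygen pattern. C6-C1-C2 is a 4-aryloxyacetoacetate in disguise, and C3-C4-C5 is 2-methoxymalonaldehyde, whose two ends are identical. A single TiCl4-mediated [3+3] cyclocondensation makes both bonds, closes and aromatises ring A, and leaves an ester on C6. Its precursor is the 1,3-bis(trimethylsilyloxy)diene of methyl 4-(2,4-dibromophenoxy)acetoacetate, whose aryl ether bond comes from a plain phenoxide alkylation. The partner is 1,1,2,3,3-pentamethoxypropane. The ester keeps bromine off C6 while C3 and C5 are brominated, and is then excised.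

Key step: step 5

Assumption: the target has no stereocentre. The enol ether geometries and the transient sp3 centres of the key step arise as mixtures and have no bearing on the outcome. Ring B is the 2,4-dibromophenyl ring.

Step 1
Reactants: 1 2,4-dibromophenol; 2 methyl 4-chloroacetoacetate
Product: 3 methyl 4-(2,4-dibromophenoxy)-3-oxobutanoate
Conditions: NaH (2.2 equiv), NaI (10 mol %), THF, 0 to 50 °C; aq. HCl
Reagents that add atoms: none
Why: Williamson-type SN2 displacement, in which the second equivalent of NaH stores the beta-keto ester as its sodium enolate and so protects the ketone from aldol and Darzens-type side reactions while the phenoxide attacks the primary C-Cl carbon, a known entry to 4-aryloxyacetoacetates.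

Step 2
Reactants: 3 methyl 4-(2,4-dibromophenoxy)-3-oxobutanoate
Product: 5 4-(2,4-dibromophenoxy)-1-methoxy-1,3-bis(trimethylsilyloxy)buta-1,3-diene (E/Z mixture), via mono(silyl enol ether) 4 (not isolated)
Conditions: TMSOTf (2.3 equiv), Et3N (3 equiv), Et2O, 0 °C to rt; decant from the ammonium salt, concentrate, use crude
Reagents that add atoms: trimethylsilyl trifluoromethanesulfonate, C[Si](C)(C)OS(=O)(=O)C(F)(F)F
Why: Soft enolisation with a silyl triflate and a tertiary amine, a known one-flask route from beta-keto esters to 1,3-bis(silyloxy)dienes, silylates the enol oxygen first (4) and then the conjugated ester oxygen, so that Et3N can remove an OCH2 proton already acidified by OAr, and it spares ring B a lithium amide that could metalate the C-H between its two bromines.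

Step 3
Reactants: 6 1,1,2-trimethoxyethane
Product: 7 1,2-dimethoxyethene (E/Z mixture)
Conditions: TMSOTf (1.1 equiv), iPr2NEt (1.2 equiv), CH2Cl2, -20 °C to rt; decant from the salt, fractional distillation
Reagents that add atoms: none
Why: Silyl-triflate-mediated elimination of methanol from an acetal, in which TMSOTf removes one methoxy group as its silyl ether and the hindered amine deprotonates the oxocarbenium ion at the neighbouring CH2, is the known mild substitute for gas-phase cracking.

Step 4
Reactants: 7 1,2-dimethoxyethene; 8 trimethyl orthoformate
Product: 9 1,1,2,3,3-pentamethoxypropane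
Conditions: 8 (4 equiv, as solvent), BF3·OEt2 (2 mol %), slow addition of 7, 0 °C to rt; K2CO3, distillation
Reagents that add atoms: none
Why: Lewis-acid-catalysed addition of an orthoformate to an enol ether (the dimethoxycarbenium ion adds to the electron-rich alkene and methoxide transfer caps the new oxocarbenium ion) is the standard route to malonaldehyde bis(acetals), and excess 8 with slow addition of 7 should suppress telomerisation.

Step 5
Reactants: 5 4-(2,4-dibromophenoxy)-1-methoxy-1,3-bis(trimethylsilyloxy)buta-1,3-diene; 9 1,1,2,3,3-pentamethoxypropane
Product: 12 methyl 3-(2,4-dibromophenoxy)-2-hydroxy-5-methoxybenzoate, via open-chain Mukaiyama adduct 10 (not isolated), via trimethoxycyclohexanone ester 11 (not isolated)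
Conditions: TiCl4 (2 equiv), 4 Å MS, CH2Cl2 (concentrated), -78 to 20 °C; aq. HCl
Reagents that add atoms: none
Why: TiCl4 ionises one acetal end of 9, and the terminal, OAr-bearing carbon of 5, the most nucleophilic site of a 1,3-bis(silyloxy)diene, adds to the oxocarbenium ion in a vinylogous Mukaiyama reaction (C2-C3), which leaves 10 as the C6=C1 silyl enol ether of a beta-keto ester. Ionisation of the second acetal then lets C6 attack C5; because the enol double bond C6=C1 lies inside the forming ring and the C=O+ bond outside it, the closure is 6-(enolendo)-exo-trig, an allowed mode for a six-membered ring, and gives 11. The methoxy groups on C3 and C5 sit beta to the ketone and to the keto ester carbon and leave by E1cB-type loss of methanol, after which the 4H-dienone tautomerises to the phenol, so that only the C4 methoxy group, which has no such exit, is kept. The closest known reaction type is the Lewis-acid-mediated formal [3+3] cyclocondensation of 1,3-bis(silyloxy)buta-1,3-dienes with malonaldehyde bis(acetals) to salicylates, established separately for 4-aryloxy dienes and for 2-substituted bis(acetals). No stereocentre survives, since the sp3 centres of 10 and 11 form as mixtures and are erased on aromatisation. Regioselectivity is not required because both ends of 9 are identical, and the selectivity that is required, one-to-one cyclisation ahead of protodesilylation or double addition, rests on the low starting temperature, the concentrated solution and the intramolecular second bond formation.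

Step 6
Reactants: 12 methyl 3-(2,4-dibromophenoxy)-2-hydroxy-5-methoxybenzoate
Product: 14 methyl 4,6-dibromo-3-(2,4-dibromophenoxy)-2-hydroxy-5-methoxybenzoate, via C5 monobromide 13 (not isolated)
Conditions: Br2 (2.3 equiv), AcOH, 20 to 45 °C, dark; aq. NaHSO3
Reagents that add atoms: bromine, BrBr
Why: Electrophilic aromatic bromination should take the only two C-H positions of ring A, because C3 and C5 are each ortho to OMe and ortho or para to OAr (the two meta-related ether donors reinforce each other), the ester occupies C6 where the phenol would otherwise direct bromine, the acidic medium keeps ipso attack para to OH reversible, and the one accessible position of ring B is meta to both of its bromines and far less reactive.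

Step 7
Reactants: 14 methyl 4,6-dibromo-3-(2,4-dibromophenoxy)-2-hydroxy-5-methoxybenzoate
Product: 15 4,6-dibromo-3-(2,4-dibromophenoxy)-2-hydroxy-5-methoxybenzoic acid
Conditions: KOH (10 equiv), MeOH-H2O (3:1), reflux; aq. HCl, 0 °C
Reagents that add atoms: potassium hydroxide, [K+].[OH-]
Why: BAc2 saponification of a salicylate, in which the known general-base assistance by the neighbouring phenoxide should offset the crowding by C5-Br, while the aryl methyl ether, the diaryl ether and the four C-Br bonds are inert to aqueous hydroxide at this temperature.

Step 8
Reactants: 15 4,6-dibromo-3-(2,4-dibromophenoxy)-2-hydroxy-5-methoxybenzoic acid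
Product: 16 3,5-dibromo-2-(2,4-dibromophenoxy)-4-methoxyphenol (target)
Conditions: Ag2CO3 (10 mol %), AcOH (10 mol %), DMSO, 110-120 °C
Reagents that add atoms: none
Why: Silver-catalysed protodecarboxylation of an ortho-substituted benzoic acid, in which the monovalent silver carboxylate extrudes CO2 with help from both ortho substituents (O and Br) and from strain relief in the hexasubstituted ring and the aryl-silver species is then protonated, needs neither copper nor hot strong base, so the C-Br bonds persist and the C1-OH cannot displace the ortho bromine of ring B.

Compound list
1 | 2,4-dibromophenol | Oc1ccc(Br)cc1Br | starting material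
2 | methyl 4-chloroacetoacetate | COC(=O)CC(=O)CCl | starting material
3 | methyl 4-(2,4-dibromophenoxy)-3-oxobutanoate | COC(=O)CC(=O)COc1ccc(Br)cc1Br | intermediate
4 | methyl 4-(2,4-dibromophenoxy)-3-(trimethylsilyloxy)but-2-enoate (E/Z mixture, not isolated) | COC(=O)C=C(O[Si](C)(C)C)COc1ccc(Br)cc1Br | intermediate
5 | 4-(2,4-dibromophenoxy)-1-methoxy-1,3-bis(trimethylsilyloxy)buta-1,3-diene (E/Z mixture) | COC(O[Si](C)(C)C)=CC(O[Si](C)(C)C)=COc1ccc(Br)cc1Br | intermediate
6 | 1,1,2-trimethoxyethane | COCC(OC)OC | starting material
7 | 1,2-dimethoxyethene (E/Z mixture) | COC=COC | intermediate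
8 | trimethyl orthoformate | COC(OC)OC | starting material
9 | 1,1,2,3,3-pentamethoxypropane | COC(OC)C(OC)C(OC)OC | intermediate
10 | methyl 4-(2,4-dibromophenoxy)-5,6,7,7-tetramethoxy-3-(trimethylsilyloxy)hept-2-enoate (mixture of isomers, not isolated) | COC(=O)C=C(O[Si](C)(C)C)C(Oc1ccc(Br)cc1Br)C(OC)C(OC)C(OC)OC | intermediate
11 | methyl 3-(2,4-dibromophenoxy)-4,5,6-trimethoxy-2-oxocyclohexane-1-carboxylate (mixture of diastereomers, not isolated) | COC(=O)C1C(OC)C(OC)C(OC)C(Oc2ccc(Br)cc2Br)C1=O | intermediate
12 | methyl 3-(2,4-dibromophenoxy)-2-hydroxy-5-methoxybenzoate | COC(=O)c1cc(OC)cc(Oc2ccc(Br)cc2Br)c1O | intermediate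
13 | methyl 6-bromo-3-(2,4-dibromophenoxy)-2-hydroxy-5-methoxybenzoate (not isolated) | COC(=O)c1c(Br)c(OC)cc(Oc2ccc(Br)cc2Br)c1O | intermediate
14 | methyl 4,6-dibromo-3-(2,4-dibromophenoxy)-2-hydroxy-5-methoxybenzoate | COC(=O)c1c(Br)c(OC)c(Br)c(Oc2ccc(Br)cc2Br)c1O | intermediate
15 | 4,6-dibromo-3-(2,4-dibromophenoxy)-2-hydroxy-5-methoxybenzoic acid | OC(=O)c1c(Br)c(OC)c(Br)c(Oc2ccc(Br)cc2Br)c1O | intermediate
16 | 3,5-dibromo-2-(2,4-dibromophenoxy)-4-methoxyphenol | COc1c(Br)cc(O)c(Oc2ccc(Br)cc2Br)c1Br | target

Total step count: 8. Longest linear sequence: 6 steps (steps 1, 2, 5, 6, 7, 8; the branch through steps 3 and 4 is equally long).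

Steps most likely to fail

Step 5. The C4 methoxy group inductively slows ionisation of the neighbouring acetals. Protodesilylation of the diene by traces of HCl may therefore outrun the first C-C bond formation, or the cascade may stall before ring closure. The fallback sets out from 9. Controlled hydrolysis with one equivalent of water and catalytic p-toluenesulfonic acid, with methanol distilled off, should give 2,3-dimethoxyprop-2-enal F1. Its free aldehyde needs no ionisation. TiCl4-mediated cyclocondensation of F1 with 5 belongs to the 3-alkoxyenal and 3-alkoxyenone branch of the same [3+3] family: a Mukaiyama aldol addition is followed by conjugate addition-elimination. It forms the same two bonds, again with no regiochemical issue after aromatisation, and comes back to the route at 12.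

Step 6. The second bromination, at C3, is wedged between OAr and OMe and lies para to the ester, so it may stall. During long exposure, ipso attack of bromine para to the free phenol may also end in oxidative loss of the C4 methyl group. The fallback sets out from 12. Acetylation (Ac2O, pyridine) should give methyl 2-acetoxy-3-(2,4-dibromophenoxy)-5-methoxybenzoate F2. With the phenol masked the quinone-forming pathway is closed, so a much stronger brominating system can be used in stoichiometric amount (NBS, 2.2 equiv, CF3CO2H with catalytic H2SO4, rt). This should give methyl 2-acetoxy-4,6-dibromo-3-(2,4-dibromophenoxy)-5-methoxybenzoate F3. The hydroxide treatment of step 7 then removes the acetate and the methyl ester together, and the route is rejoined at 15.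

Step 7. Attack of hydroxide at an acyl carbon flanked by a phenoxide and C5-Br on a hexasubstituted ring may be too slow to be useful. The fallback sets out from 14 and changes the site of cleavage from the acyl carbon to the ester methyl carbon. LiI (5 equiv) in refluxing pyridine dealkylates by SN2 (BAl2), which is indifferent to crowding at the carbonyl. The carboxylate is a far better leaving group than the C4 aryloxide, so the aryl methyl ether should survive if the reaction is stopped at full ester conversion. Acidic work-up comes back to the route at 15, and this detour creates no new compound (F0).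

Further compounds
F1 | step 5 | 2,3-dimethoxyprop-2-enal (E/Z mixture) | COC=C(OC)C=O
F2 | step 6 | methyl 2-acetoxy-3-(2,4-dibromophenoxy)-5-methoxybenzoate | COC(=O)c1cc(OC)cc(Oc2ccc(Br)cc2Br)c1OC(C)=O
F3 | step 6 | methyl 2-acetoxy-4,6-dibromo-3-(2,4-dibromophenoxy)-5-methoxybenzoate | COC(=O)c1c(Br)c(OC)c(Br)c(Oc2ccc(Br)cc2Br)c1OC(C)=O
F0 | step 7 | none | none
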